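## Retrosynthetic overview

1. The target is cut at the (E)-C5=C6 bond (Julia–Kocienski olefination, last step) into an α-quaternary aldehyde (C1–C5, C21–C32) and a tetrazolyl sulfone (C6–C20).
2. The aldehyde comes from a vinyl oxirane by a stereospecific 1,2-vinyl shift (epoxide → aldehyde) that creates the C3 quaternary centre. The oxirane comes from the Sharpless epoxide of an (E,E)-trienol by oxidation and methylenation.
3. The trienol is built from a C9 alkyne by two Zr-catalysed methylaluminations (E alkenes). C28 comes from ethyl (S)-lactate through a pinacol-type 1,2-isopropenyl shift.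
4. The sulfone comes from (S)-3,4-dimethylcyclohexenone by Me2CuLi addition and trans enolate alkylation with a chiral iodo ester (sets C11), then methylenation. C7 is set by Ru–BINAP hydrogenation and C16 by an organocatalytic Michael addition.
5. Rings: only ring A (the cyclohexane) is built, first in the western fragment, by Robinson annulation of propanal and methyl vinyl ketone. The oxirane is transient.

Assumption: atom labels C1–C32 follow the order of the target SMILES, and small carbon donors (organometallics, Me3Al, ethylene oxide, ylide) are treated as reagents, not numbered.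

## Route

Step 1
Reactants: 1 ethyl (S)-lactate
Product: 2 ethyl (2S)-2-[(methylsulfonyl)oxy]propanoate
Conditions: MsCl, Et3N, CH2Cl2, 0 °C
Reagents that add atoms: methanesulfonyl chloride, CS(=O)(=O)Cl
Why: Sulfonylation of the secondary alcohol turns the lactate oxygen into the leaving group for the later 1,2-shift; the stereocentre is not touched.

Step 2
Reactants: 2 ethyl (2S)-2-[(methylsulfonyl)oxy]propanoate
Product: 4 (2S,3RS)-3-hydroxy-4-methylpent-4-en-2-yl methanesulfonate, via (2S)-2-[(methylsulfonyl)oxy]propanal 3 (not isolated)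
Conditions: iBu2AlH (1.05 equiv), CH2Cl2, −78 °C; then CH2=C(CH3)MgBr (2 equiv), THF, −78 → −40 °C; aq. NH4Cl at −40 °C
Reagents that add atoms: isopropenylmagnesium bromide, CC(=C)[Mg]Br
Why: One-pot ester semi-reduction and Grignard addition (reductive alkenylation); the new carbinol centre needs no control because it becomes a carbonyl in step 3.

Step 3
Reactants: 4 (2S,3RS)-3-hydroxy-4-methylpent-4-en-2-yl methanesulfonate
Product: 6 (2S)-2,3-dimethylbut-3-en-1-ol, via (2S)-2,3-dimethylbut-3-enal 5 (not isolated)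
Conditions: Et3Al (3 equiv), CH2Cl2, −78 → 0 °C; then iBu2AlH, −78 °C
Reagents that add atoms: none
Why: Pinacol-type (Suzuki–Tsuchihashi) rearrangement: the aluminium alkoxide drives a 1,2-shift of the isopropenyl group onto the mesylate carbon with inversion, which sets C28, and the epimerisable β,γ-unsaturated aldehyde is reduced in the same flask.

Step 4
Reactants: 6 (2S)-2,3-dimethylbut-3-en-1-ol
Product: 7 (3S)-4-iodo-2,3-dimethylbut-1-ene
Conditions: I2, PPh3, imidazole, CH2Cl2, 0 °C
Reagents that add atoms: iodine, II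
Why: Appel-type iodination of a primary alcohol under neutral conditions; the adjacent stereocentre is not involved.

Step 5
Reactants: 7 (3S)-4-iodo-2,3-dimethylbut-1-ene
Product: 9 (5R)-5,6-dimethylhept-6-en-1-yne, via C-silyl alkyne 8 (not isolated)
Conditions: CH3C≡CSiMe3, nBuLi, THF, −78 °C; 7, DMPU, −78 °C → rt; then K2CO3 (0.2 equiv), MeOH, rt
Reagents that add atoms: 1-(trimethylsilyl)prop-1-yne, CC#C[Si](C)(C)C
Why: SN2 alkylation of the propargylic lithium reagent (alkyl halides give the propargyl, not the allenyl, product), then base-catalysed C-desilylation in the same flask.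

Step 6
Reactants: 9 (5R)-5,6-dimethylhept-6-en-1-yne
Product: 12 (3E,7R)-4,7,8-trimethylnona-3,8-dien-1-ol, via alkenylalane 10 (not isolated), via lithium alkenylalanate 11 (not isolated)
Conditions: Me3Al (2 equiv), Cp2ZrCl2 (25 mol%), CH2Cl2, 0 °C → rt; evaporate; nBuLi, hexane/THF, −78 °C; ethylene oxide, −78 → 0 °C
Reagents that add atoms: trimethylaluminium, C[Al](C)C; ethylene oxide, C1CO1
Why: Negishi zirconium-catalysed carboalumination adds Me and Al syn across the terminal alkyne (E-C23=C24; the isopropenyl group is inert), and the alanate opens ethylene oxide to add C21–C22.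

Step 7
Reactants: 12 (3E,7R)-4,7,8-trimethylnona-3,8-dien-1-ol
Product: 13 (3E,7R)-1-iodo-4,7,8-trimethylnona-3,8-diene
Conditions: I2, PPh3, imidazole, CH2Cl2, 0 °C
Reagents that add atoms: iodine, II
Why: Appel-type iodination of the primary homoallylic alcohol; alkene geometry and C28 are untouched.

Step 8
Reactants: 13 (3E,7R)-1-iodo-4,7,8-trimethylnona-3,8-diene
Product: 14 (5E,9R)-6,9,10-trimethylundeca-5,10-dien-1-yne
Conditions: LiC≡CH·H2NCH2CH2NH2, DMSO, 10 °C → rt
Reagents that add atoms: lithium acetylide–ethylenediamine complex, [Li]C#C.NCCN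
Why: SN2 alkylation of lithium acetylide by a primary iodide in a dipolar aprotic solvent.

Step 9
Reactants: 14 (5E,9R)-6,9,10-trimethylundeca-5,10-dien-1-yne
Product: 17 (2E,6E,10R)-3,7,10,11-tetramethyldodeca-2,6,11-trien-1-ol, via alkenylalane 15 (not isolated), via lithium alkenylalanate 16 (not isolated)
Conditions: Me3Al (2 equiv), Cp2ZrCl2 (25 mol%), CH2Cl2, 0 °C → rt; evaporate; nBuLi, hexane/THF, −78 °C; (CH2O)n, → rt
Reagents that add atoms: trimethylaluminium, C[Al](C)C; formaldehyde (as paraformaldehyde), C=O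
Why: Second Negishi syn carboalumination (E trisubstituted alkene, other alkenes inert), and hydroxymethylation of the alanate gives the allylic alcohol.

Step 10
Reactants: 17 (2E,6E,10R)-3,7,10,11-tetramethyldodeca-2,6,11-trien-1-ol
Product: 18 [(2S,3S)-3-methyl-3-[(3E,7R)-4,7,8-trimethylnona-3,8-dien-1-yl]oxiran-2-yl]methanol
Conditions: Ti(OiPr)4 (10 mol%), L-(+)-diethyl tartrate (12 mol%), tBuOOH, 4 Å sieves, CH2Cl2, −20 °C
Reagents that add atoms: tert-butyl hydroperoxide, CC(C)(C)OO
Why: Sharpless asymmetric epoxidation: the allylic hydroxyl directs titanium so only the 2,3-alkene reacts, and L-(+)-tartrate gives the (2S,3S)-epoxide whose configuration is later transferred to C3.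

Step 11
Reactants: 18 [(2S,3S)-3-methyl-3-[(3E,7R)-4,7,8-trimethylnona-3,8-dien-1-yl]oxiran-2-yl]methanol
Product: 20 (2S,3S)-3-ethenyl-2-methyl-2-[(3E,7R)-4,7,8-trimethylnona-3,8-dien-1-yl]oxirane, via epoxy aldehyde 19 (not isolated)
Conditions: (COCl)2, DMSO, CH2Cl2, −78 °C; Et3N; then Ph3P=CH2 (3 equiv, from Ph3PCH3Br, KN(SiMe3)2), THF, −78 → 0 °C
Reagents that add atoms: methylidenetriphenylphosphorane, C=P(c1ccccc1)(c1ccccc1)c1ccccc1
Why: Swern oxidation followed by Wittig methylenation in the same flask, so the sensitive epoxy aldehyde is not isolated; neither operation touches the oxirane stereocentres.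

Step 12
Reactants: 20 (2S,3S)-3-ethenyl-2-methyl-2-[(3E,7R)-4,7,8-trimethylnona-3,8-dien-1-yl]oxirane
Product: 21 (2S,5E,9R)-2-ethenyl-2,6,9,10-tetramethylundeca-5,10-dienal
Conditions: MeAl(OC6H2-4-Br-2,6-tBu2)2 (1.2 equiv), CH2Cl2, −78 → −40 °C
Reagents that add atoms: none
Why: Proposed new method: the bulky aluminium Lewis acid binds the oxirane oxygen and ionises the C–O bond at the fully substituted carbon; the vinyl group on the neighbouring carbon bridges (cyclopropylcarbinyl-type cation) and shifts 1,2 anti to the departing oxygen, so C3 is inverted and the (2S,3S)-oxirane gives the (S)-aldehyde with vinyl, methyl and chain in place. The bulk of the reagent disfavours hydride shift, and the cation cannot cyclise onto C23=C24 without forming a secondary cation. The closest known reactions are the rearrangement of trisubstituted epoxides to α-quaternary aldehydes by alkyl shift and of 2,3-epoxy silyl ethers by siloxymethyl shift with the same reagent (Meinwald/semipinacol type); an alkenyl shift onto a non-stabilised dialkyl oxirane carbon that carries a polyene chain has not been shown.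

Step 13
Reactants: 22 3-methylideneoxolan-2-one (α-methylene-γ-butyrolactone)
Product: 23 (3S)-3-methyloxolan-2-one
Conditions: H2 (100 atm), Ru(OAc)2[(R)-BINAP] (0.5 mol%), CH2Cl2, 50 °C
Reagents that add atoms: none
Why: Noyori-type asymmetric hydrogenation of the α-methylene lactone (carbonyl-directed); the (R)-BINAP complex, mirror image of the one that gives the R lactone, sets C7.

Step 14
Reactants: 23 (3S)-3-methyloxolan-2-one
Product: 24 ethyl (2S)-4-iodo-2-methylbutanoate
Conditions: Me3SiI (1.2 equiv), EtOH (3 equiv), CH2Cl2, rt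
Reagents that add atoms: iodotrimethylsilane, C[Si](C)(C)I; ethanol, CCO
Why: Lewis-acid lactone opening: iodide attacks the O-alkyl carbon of the silylated lactone (SN2) and ethanol esterifies the silyl ester; the α-stereocentre is not involved.

Step 15
Reactants: 25 propanal; 26 but-3-en-2-one (methyl vinyl ketone)
Product: 28 (4S)-4-methylcyclohex-2-en-1-one, via (2S)-2-methyl-5-oxohexanal 27 (not isolated)
Conditions: (R)-2-[methoxy(diphenyl)methyl]pyrrolidine (5 mol%), ethyl 3,4-dihydroxybenzoate (20 mol%), neat, 4 °C; then LiOH (cat.), iPrOH, rt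
Reagents that add atoms: none
Why: Organocatalytic Robinson annulation: enamine Michael addition of propanal, with one face shielded by the diarylmethyl group, sets C16, and intramolecular aldol condensation closes ring A.

Step 16
Reactants: 28 (4S)-4-methylcyclohex-2-en-1-one
Product: 29 trimethyl{[(3R,4S)-3,4-dimethylcyclohex-1-en-1-yl]oxy}silane
Conditions: Me2CuLi (from MeLi, CuI), Me3SiCl, Et2O/THF, −78 °C; Et3N
Reagents that add atoms: lithium dimethylcuprate, [Li+].C[Cu-]C; chlorotrimethylsilane, C[Si](C)(C)Cl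
Why: Cuprate 1,4-addition (anti to the C4 methyl group) with in situ O-silylation of the enolate; the new C3 stereocentre is erased in step 17.

Step 17
Reactants: 29 trimethyl{[(3R,4S)-3,4-dimethylcyclohex-1-en-1-yl]oxy}silane
Product: 30 (4S)-3,4-dimethylcyclohex-2-en-1-one
Conditions: Pd(OAc)2 (10 mol%), O2 (1 atm), DMSO, 60 °C
Reagents that add atoms: none
Why: Saegusa–Ito dehydrogenation (aerobic, palladium-catalysed) of the silyl enol ether regenerates the enone with the 3-methyl group in place; the γ-stereocentre is untouched.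

Step 18
Reactants: 30 (4S)-3,4-dimethylcyclohex-2-en-1-one; 24 ethyl (2S)-4-iodo-2-methylbutanoate
Product: 32 ethyl (2S)-2-methyl-4-[(1R,3S)-2,2,3-trimethyl-6-oxocyclohexyl]butanoate, via lithium enolate 31 (not isolated)
Conditions: Me2CuLi (from MeLi, CuI), Et2O, 0 °C; then 24, DMPU/THF, −30 °C → rt
Reagents that add atoms: lithium dimethylcuprate, [Li+].C[Cu-]C
Why: Conjugate addition builds the gem-dimethyl carbon C18 and gives the enolate regiospecifically; SN2 alkylation is axial, anti to the pseudoaxial C18 methyl group and on the face opposite the equatorial C16 methyl group, which sets C11 trans to C16.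

Step 19
Reactants: 32 ethyl (2S)-2-methyl-4-[(1R,3S)-2,2,3-trimethyl-6-oxocyclohexyl]butanoate
Product: 33 ethyl (2S)-2-methyl-4-[(1S,3S)-2,2,3-trimethyl-6-methylidenecyclohexyl]butanoate
Conditions: Zn, CH2Br2, TiCl4, THF/CH2Cl2, 0 °C → rt
Reagents that add atoms: dibromomethane, BrCBr
Why: Takai–Lombardo methylenation is non-basic, so the epimerisable α-centre C11 is preserved and the ester is left alone.

Step 20
Reactants: 33 ethyl (2S)-2-methyl-4-[(1S,3S)-2,2,3-trimethyl-6-methylidenecyclohexyl]butanoate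
Product: 34 (2S)-2-methyl-4-[(1S,3S)-2,2,3-trimethyl-6-methylidenecyclohexyl]butan-1-ol
Conditions: LiAlH4, THF, 0 °C
Reagents that add atoms: none
Why: Hydride reduction of the ester to the primary alcohol; the alkene and all stereocentres are inert.

Step 21
Reactants: 34 (2S)-2-methyl-4-[(1S,3S)-2,2,3-trimethyl-6-methylidenecyclohexyl]butan-1-ol
Product: 35 5-({(2S)-2-methyl-4-[(1S,3S)-2,2,3-trimethyl-6-methylidenecyclohexyl]butyl}sulfanyl)-1-phenyl-1H-tetrazole
Conditions: 1-phenyl-1H-tetrazole-5-thiol, PPh3, iPrO2CN=NCO2iPr, THF, 0 °C → rt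
Reagents that add atoms: 1-phenyl-1H-tetrazole-5-thiol, Sc1nnnn1-c1ccccc1
Why: Mitsunobu thioetherification of the primary alcohol with the acidic tetrazole thiol.

Step 22
Reactants: 35 5-({(2S)-2-methyl-4-[(1S,3S)-2,2,3-trimethyl-6-methylidenecyclohexyl]butyl}sulfanyl)-1-phenyl-1H-tetrazole
Product: 36 5-({(2S)-2-methyl-4-[(1S,3S)-2,2,3-trimethyl-6-methylidenecyclohexyl]butyl}sulfonyl)-1-phenyl-1H-tetrazole
Conditions: (NH4)6Mo7O24·4H2O (10 mol%), 30% H2O2, EtOH, 0 °C → rt
Reagents that add atoms: hydrogen peroxide, OO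
Why: Molybdate-catalysed peroxide oxidation of sulfide to sulfone, selective over the unactivated 1,1-disubstituted alkene.

Step 23
Reactants: 36 5-({(2S)-2-methyl-4-[(1S,3S)-2,2,3-trimethyl-6-methylidenecyclohexyl]butyl}sulfonyl)-1-phenyl-1H-tetrazole; 21 (2S,5E,9R)-2-ethenyl-2,6,9,10-tetramethylundeca-5,10-dienal
Product: 37 (1S,3S)-1-[(3S,4E,6S,9E,13R)-6-ethenyl-3,6,10,13,14-pentamethylpentadeca-4,9,14-trien-1-yl]-2,2,3-trimethyl-6-methylidenecyclohexane (CNP0293684.2)
Conditions: KN(SiMe3)2 added to 36 and 21, DME, −60 °C → rt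
Reagents that add atoms: none
Why: Julia–Kocienski olefination: the metalated tetrazolyl sulfone adds to the non-enolisable aldehyde and Smiles rearrangement with loss of SO2 gives the E alkene (potassium counter-ion in an ether solvent favours E); no stereocentre can epimerise.

## Compound list

1 | ethyl (S)-lactate | CCOC(=O)[C@H](C)O | starting material
2 | ethyl (2S)-2-[(methylsulfonyl)oxy]propanoate | CCOC(=O)[C@H](C)OS(C)(=O)=O | intermediate
3 | (2S)-2-[(methylsulfonyl)oxy]propanal (formed in the flask) | C[C@H](OS(C)(=O)=O)C=O | intermediate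
4 | (2S,3RS)-3-hydroxy-4-methylpent-4-en-2-yl methanesulfonate | CC(=C)C(O)[C@H](C)OS(C)(=O)=O | intermediate
5 | (2S)-2,3-dimethylbut-3-enal (formed in the flask) | O=C[C@@H](C)C(=C)C | intermediate
6 | (2S)-2,3-dimethylbut-3-en-1-ol | OC[C@@H](C)C(=C)C | intermediate
7 | (3S)-4-iodo-2,3-dimethylbut-1-ene | IC[C@@H](C)C(=C)C | intermediate
8 | trimethyl[(5R)-5,6-dimethylhept-6-en-1-yn-1-yl]silane (formed in the flask) | C[Si](C)(C)C#CCC[C@@H](C)C(=C)C | intermediate
9 | (5R)-5,6-dimethylhept-6-en-1-yne | C#CCC[C@@H](C)C(=C)C | intermediate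
10 | dimethyl[(1E,5R)-2,5,6-trimethylhepta-1,6-dien-1-yl]alumane (formed in the flask) | C[Al](C)/C=C(\C)CC[C@@H](C)C(=C)C | intermediate
11 | lithium butyl(dimethyl)[(1E,5R)-2,5,6-trimethylhepta-1,6-dien-1-yl]aluminate (formed in the flask) | [Li+].CCCC[Al-](C)(C)/C=C(\C)CC[C@@H](C)C(=C)C | intermediate
12 | (3E,7R)-4,7,8-trimethylnona-3,8-dien-1-ol | OCC/C=C(\C)CC[C@@H](C)C(=C)C | intermediate
13 | (3E,7R)-1-iodo-4,7,8-trimethylnona-3,8-diene | ICC/C=C(\C)CC[C@@H](C)C(=C)C | intermediate
14 | (5E,9R)-6,9,10-trimethylundeca-5,10-dien-1-yne | C#CCC/C=C(\C)CC[C@@H](C)C(=C)C | intermediate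
15 | dimethyl[(1E,5E,9R)-2,6,9,10-tetramethylundeca-1,5,10-trien-1-yl]alumane (formed in the flask) | C[Al](C)/C=C(\C)CC/C=C(\C)CC[C@@H](C)C(=C)C | intermediate
16 | lithium butyl(dimethyl)[(1E,5E,9R)-2,6,9,10-tetramethylundeca-1,5,10-trien-1-yl]aluminate (formed in the flask) | [Li+].CCCC[Al-](C)(C)/C=C(\C)CC/C=C(\C)CC[C@@H](C)C(=C)C | intermediate
17 | (2E,6E,10R)-3,7,10,11-tetramethyldodeca-2,6,11-trien-1-ol | OC/C=C(\C)CC/C=C(\C)CC[C@@H](C)C(=C)C | intermediate
18 | [(2S,3S)-3-methyl-3-[(3E,7R)-4,7,8-trimethylnona-3,8-dien-1-yl]oxiran-2-yl]methanol | OC[C@@H]1O[C@@]1(C)CC/C=C(\C)CC[C@@H](C)C(=C)C | intermediate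
19 | (2R,3S)-3-methyl-3-[(3E,7R)-4,7,8-trimethylnona-3,8-dien-1-yl]oxirane-2-carbaldehyde (formed in the flask) | O=C[C@@H]1O[C@@]1(C)CC/C=C(\C)CC[C@@H](C)C(=C)C | intermediate
20 | (2S,3S)-3-ethenyl-2-methyl-2-[(3E,7R)-4,7,8-trimethylnona-3,8-dien-1-yl]oxirane | C=C[C@@H]1O[C@@]1(C)CC/C=C(\C)CC[C@@H](C)C(=C)C | intermediate
21 | (2S,5E,9R)-2-ethenyl-2,6,9,10-tetramethylundeca-5,10-dienal | C=C[C@@](C)(C=O)CC/C=C(\C)CC[C@@H](C)C(=C)C | intermediate
22 | 3-methylideneoxolan-2-one | C=C1CCOC1=O | starting material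
23 | (3S)-3-methyloxolan-2-one | O=C1OCC[C@@H]1C | intermediate
24 | ethyl (2S)-4-iodo-2-methylbutanoate | CCOC(=O)[C@@H](C)CCI | intermediate
25 | propanal | CCC=O | starting material
26 | but-3-en-2-one | CC(=O)C=C | starting material
27 | (2S)-2-methyl-5-oxohexanal (formed in the flask) | CC(=O)CC[C@H](C)C=O | intermediate
28 | (4S)-4-methylcyclohex-2-en-1-one | O=C1CC[C@H](C)C=C1 | intermediate
29 | trimethyl{[(3R,4S)-3,4-dimethylcyclohex-1-en-1-yl]oxy}silane | C[Si](C)(C)OC1=C[C@H](C)[C@@H](C)CC1 | intermediate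
30 | (4S)-3,4-dimethylcyclohex-2-en-1-one | O=C1CC[C@H](C)C(C)=C1 | intermediate
31 | lithium (4S)-3,3,4-trimethylcyclohex-1-en-1-olate (formed in the flask) | [Li]OC1=CC(C)(C)[C@@H](C)CC1 | intermediate
32 | ethyl (2S)-2-methyl-4-[(1R,3S)-2,2,3-trimethyl-6-oxocyclohexyl]butanoate | CCOC(=O)[C@@H](C)CC[C@H]1C(=O)CC[C@H](C)C1(C)C | intermediate
33 | ethyl (2S)-2-methyl-4-[(1S,3S)-2,2,3-trimethyl-6-methylidenecyclohexyl]butanoate | CCOC(=O)[C@@H](C)CC[C@H]1C(=C)CC[C@H](C)C1(C)C | intermediate
34 | (2S)-2-methyl-4-[(1S,3S)-2,2,3-trimethyl-6-methylidenecyclohexyl]butan-1-ol | OC[C@@H](C)CC[C@H]1C(=C)CC[C@H](C)C1(C)C | intermediate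
35 | 5-({(2S)-2-methyl-4-[(1S,3S)-2,2,3-trimethyl-6-methylidenecyclohexyl]butyl}sulfanyl)-1-phenyl-1H-tetrazole | c1ccccc1-n2nnnc2SC[C@@H](C)CC[C@H]3C(=C)CC[C@H](C)C3(C)C | intermediate
36 | 5-({(2S)-2-methyl-4-[(1S,3S)-2,2,3-trimethyl-6-methylidenecyclohexyl]butyl}sulfonyl)-1-phenyl-1H-tetrazole | c1ccccc1-n2nnnc2S(=O)(=O)C[C@@H](C)CC[C@H]3C(=C)CC[C@H](C)C3(C)C | intermediate
37 | (1S,3S)-1-[(3S,4E,6S,9E,13R)-6-ethenyl-3,6,10,13,14-pentamethylpentadeca-4,9,14-trien-1-yl]-2,2,3-trimethyl-6-methylidenecyclohexane | C=C[C@@](C)(/C=C/[C@@H](C)CC[C@H]1C(=C)CC[C@H](C)C1(C)C)CC/C=C(\C)CC[C@@H](C)C(=C)C | target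

## Step count and risks

Total steps: 23. Longest linear sequence: 13 (steps 1–12, then step 23). No protecting groups are used.

The three steps most likely to fail:

Step 12 (the proposed 1,2-vinyl shift). The oxirane could instead ionise at the allylic C–O bond (dihydrofuran or dienol) or give a hydride shift (enone). The fallback uses known chemistry, sets out from 18 and comes back at 37. Epoxy alcohol 18 is silylated (tBuMe2SiCl, imidazole, DMF) to the tert-butyldimethylsilyl ether of 18 F1. The established rearrangement of 3,3-disubstituted 2,3-epoxy silyl ethers with MeAl(OC6H2-4-Br-2,6-tBu2)2 (CH2Cl2, −78 °C; 1,2-shift of the siloxymethyl group, same anti course, same configuration at C3) gives (2S,5E,9R)-2-(tert-butyldimethylsilyloxymethyl)-2,6,9,10-tetramethylundeca-5,10-dienal F2. Julia–Kocienski olefination of this aldehyde with 36 (KN(SiMe3)2, DME) gives the silyl ether of the 3-(hydroxymethyl) analogue of 37 F3. Bu4NF (THF) then gives the 3-(hydroxymethyl) analogue of 37 F4, Dess–Martin periodinane gives the 3-formyl analogue of 37 F5, and Ph3P=CH2 gives 37. This costs two more steps than the main route.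

Step 18 (alkylation of a cuprate-derived enolate with an unactivated primary iodide, which can be slow and low-yielding). The fallback sets out from 30 and comes back at 32. Enolate 31, made as in step 18, is trapped with allyl bromide (fast SN2, same axial trans-selective attack) to give (2R,4S)-3,3,4-trimethyl-2-(prop-2-en-1-yl)cyclohexan-1-one F6. Cross-metathesis with ethyl methacrylate (second-generation Hoveyda–Grubbs catalyst, CH2Cl2, 40 °C) gives ethyl (2E)-2-methyl-4-[(1R,3S)-2,2,3-trimethyl-6-oxocyclohexyl]but-2-enoate F7. Asymmetric hydrogenation of the trisubstituted enoate with an iridium phosphine–oxazoline catalyst ([Ir(cod)(tBu-PHOX)]BArF, the enantiomer that gives 2S; H2 50 bar, CH2Cl2) sets C7 and returns 32.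

Step 8 (acetylide displacement on a homoallylic iodide, where E2 elimination to the conjugated diene competes). The fallback replaces the SN2 reaction by an sp2–sp3 cross-coupling, sets out from 9 and comes back at 14. Carboalumination of 9 as in step 6, quenched with I2 instead of ethylene oxide, gives (1E,5R)-1-iodo-2,5,6-trimethylhepta-1,6-diene F8. Negishi coupling with [4-(trimethylsilyl)but-3-yn-1-yl]zinc bromide (Pd(PPh3)4, THF, rt) gives trimethyl[(5E,9R)-6,9,10-trimethylundeca-5,10-dien-1-yn-1-yl]silane F9, and K2CO3 in MeOH returns 14.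

## Further compounds

F1 | step 12 | tert-butyldimethylsilyl ether of 18 | CC(C)(C)[Si](C)(C)OC[C@@H]1O[C@@]1(C)CC/C=C(\C)CC[C@@H](C)C(=C)C
F2 | step 12 | (2S,5E,9R)-2-(tert-butyldimethylsilyloxymethyl)-2,6,9,10-tetramethylundeca-5,10-dienal | CC(C)(C)[Si](C)(C)OC[C@@](C)(C=O)CC/C=C(\C)CC[C@@H](C)C(=C)C
F3 | step 12 | silyl ether of the 3-(hydroxymethyl) analogue of 37 (CH2OSitBuMe2 in place of the vinyl group at C3) | CC(C)(C)[Si](C)(C)OC[C@@](C)(/C=C/[C@@H](C)CC[C@H]1C(=C)CC[C@H](C)C1(C)C)CC/C=C(\C)CC[C@@H](C)C(=C)C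
F4 | step 12 | 3-(hydroxymethyl) analogue of 37 (CH2OH in place of the vinyl group at C3) | OC[C@@](C)(/C=C/[C@@H](C)CC[C@H]1C(=C)CC[C@H](C)C1(C)C)CC/C=C(\C)CC[C@@H](C)C(=C)C
F5 | step 12 | 3-formyl analogue of 37 (CHO in place of the vinyl group at C3) | O=C[C@@](C)(/C=C/[C@@H](C)CC[C@H]1C(=C)CC[C@H](C)C1(C)C)CC/C=C(\C)CC[C@@H](C)C(=C)C
F6 | step 18 | (2R,4S)-3,3,4-trimethyl-2-(prop-2-en-1-yl)cyclohexan-1-one | C=CC[C@H]1C(=O)CC[C@H](C)C1(C)C
F7 | step 18 | ethyl (2E)-2-methyl-4-[(1R,3S)-2,2,3-trimethyl-6-oxocyclohexyl]but-2-enoate | CCOC(=O)/C(C)=C/C[C@H]1C(=O)CC[C@H](C)C1(C)C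
F8 | step 8 | (1E,5R)-1-iodo-2,5,6-trimethylhepta-1,6-diene | I/C=C(\C)CC[C@@H](C)C(=C)C
F9 | step 8 | trimethyl[(5E,9R)-6,9,10-trimethylundeca-5,10-dien-1-yn-1-yl]silane | C[Si](C)(C)C#CCC/C=C(\C)CC[C@@H](C)C(=C)C
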